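**Strategy.** The flavonol is cut at the aryl–oxygen bond O1–C8a of the pyranone (ring C). That bond lies on the fully substituted ring A, next to C4a, which carries the C4 carbonyl. An enolate oxygen can therefore be joined to C8a at the expense of a bromide placed there. A copper-catalysed intramolecular O-arylation of a 1-(2-bromoaryl)-1,3-diketone forms O1–C8a and closes ring C in one operation, giving the flavone at its final oxidation level. The precursor is a 2-benzyloxy-1,3-diketone flanked by a 2-bromo-3,4,5,6-tetramethoxyphenyl ketone and a 4-methoxyphenyl ketone. The benzyl ether carries the C3 oxygen and is removed last.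

Key step: step 6

Remark: Weinreb amide 5 and Grignard solution 6 are assumed to be purchased materials.
Remark: C2 of diketone 11 is a stereocentre only in the keto tautomer; it is racemic, epimerises through the enol and becomes sp2 (C3) in 13. The target has no stereocentre.

Step 1
Reactants: 1 1,2,3,4-tetramethoxybenzene
Product: 3 2,3,4,5-tetramethoxybenzaldehyde, via α-chloro ether 2 (not isolated)
Conditions: Cl2CHOMe (1.2 equiv), TiCl4 (2 equiv), CH2Cl2, 0 °C; then ice-water
Reagents that add atoms: dichloromethyl methyl ether COC(Cl)Cl; water O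
Why: Rieche formylation (electrophilic aromatic substitution): the two free positions of 1 are equivalent by symmetry and each is ortho and para to a methoxy group, so one aldehyde should result once chloro ether 2 is hydrolysed, and the formyl group deactivates the ring against a second substitution.

Step 2
Reactants: 3 2,3,4,5-tetramethoxybenzaldehyde
Product: 4 2-bromo-3,4,5,6-tetramethoxybenzaldehyde
Conditions: NBS (1.05 equiv), MeCN, rt to 50 °C, dark
Reagents that add atoms: N-bromosuccinimide O=C1CCC(=O)N1Br
Why: Electrophilic aromatic bromination: the single remaining ring C–H is ortho and para to methoxy groups and should be substituted as in the known ortho-bromination of polymethoxybenzaldehydes, and brominating at the aldehyde stage avoids the ipso-bromodecarboxylation that threatens an electron-rich benzoic acid.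

Step 3
Reactants: 5 2-(benzyloxy)-N-methoxy-N-methylacetamide; 6 4-methoxyphenylmagnesium bromide
Product: 8 2-(benzyloxy)-1-(4-methoxyphenyl)ethan-1-one, via magnesium hemiaminal chelate 7 (not isolated)
Conditions: 6 (1.2 equiv, THF solution), THF, 0 °C to rt; then 1 M aq. HCl, 0 °C
Reagents that add atoms: none
Why: Weinreb ketone synthesis: the aryl Grignard reagent adds once, the five-membered magnesium chelate 7 persists until the acidic quench so no tertiary alcohol can form, and the benzyl ether is inert.

Step 4
Reactants: 8 2-(benzyloxy)-1-(4-methoxyphenyl)ethan-1-one; 4 2-bromo-3,4,5,6-tetramethoxybenzaldehyde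
Product: 10 2-(benzyloxy)-3-(2-bromo-3,4,5,6-tetramethoxyphenyl)-3-hydroxy-1-(4-methoxyphenyl)propan-1-one (racemic syn/anti mixture), via lithium Z-enolate 9 (not isolated)
Conditions: LiN(iPr)2 (1.1 equiv), 8 (1.15 equiv), THF, −78 °C; then 4 (1.0 equiv), −78 °C; AcOH in THF quench at −78 °C
Reagents that add atoms: none
Why: Directed aldol addition of a preformed lithium enolate: 8 has one enolisable position and 4 none, the chelated Z-enolate 9 adds through a closed Zimmerman–Traxler transition state (syn adduct expected to predominate), and the two new stereocentres are deliberately left uncontrolled because C3 is oxidised in step 5 and C2 becomes epimerisable there and sp2 in step 6, while the cold acidic quench guards against retro-aldol.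

Step 5
Reactants: 10 2-(benzyloxy)-3-(2-bromo-3,4,5,6-tetramethoxyphenyl)-3-hydroxy-1-(4-methoxyphenyl)propan-1-one
Product: 11 2-(benzyloxy)-1-(2-bromo-3,4,5,6-tetramethoxyphenyl)-3-(4-methoxyphenyl)propane-1,3-dione (racemic, configurationally labile at C2)
Conditions: Dess–Martin periodinane (1.3 equiv), CH2Cl2, 0 °C to rt
Reagents that add atoms: none
Why: Dess–Martin oxidation of a β-hydroxy ketone to a 1,3-diketone: the neutral, non-basic oxidant should avoid retro-aldol, tolerate the ethers and the aryl bromide, and converge both diastereomers of 10 on one diketone.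

Step 6
Reactants: 11 2-(benzyloxy)-1-(2-bromo-3,4,5,6-tetramethoxyphenyl)-3-(4-methoxyphenyl)propane-1,3-dione
Product: 13 3-(benzyloxy)-5,6,7,8-tetramethoxy-2-(4-methoxyphenyl)-4H-chromen-4-one, via cesium enolate 12 (not isolated)
Conditions: CuI (10 mol %), 1,10-phenanthroline (20 mol %), Cs2CO3 (2 equiv), anhydrous 1,4-dioxane, 100 °C, Ar
Reagents that add atoms: none
Why: Cs2CO3 converts 11 into the delocalised enolate 12, whose oxygen on the 4-methoxybenzoyl side binds phenanthroline-ligated monovalent copper; oxidative addition into the adjacent C8a–Br bond gives an aryl trivalent copper species, and C–O reductive elimination forms O1–C8a. The closest known reaction type is the copper-catalysed intramolecular O-arylation (Ullmann-type C–O coupling) of 1-(2-haloaryl)-1,3-diketones to chromones and flavones, with the 2-benzyloxy group as a spectator. Ring C closes as a six-membered ring in a 6-exo-trig sense at the sp2 carbon C8a (through a seven-membered cupracycle in organometallic terms); no stereocentre is formed, and the labile C2 centre of 11 becomes the sp2 carbon C3. Oxygen arylation is secured by ring size, since attack by the enolate carbon would need a four-membered ring and the ring-A carbonyl oxygen cannot reach C8a, and the ortho acyl group assists oxidative addition at the hindered, electron-rich bromide. Anhydrous carbonate in an aprotic solvent and a non-nucleophilic ligand are chosen to hold back retro-Claisen cleavage, ligand–diketone condensation and hydrodebromination, and the large cesium counter-ion leaves the enolate free to rotate into the geometry that presents its oxygen to C8a.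

Step 7
Reactants: 13 3-(benzyloxy)-5,6,7,8-tetramethoxy-2-(4-methoxyphenyl)-4H-chromen-4-one
Product: 14 3-hydroxy-5,6,7,8-tetramethoxy-2-(4-methoxyphenyl)-4H-chromen-4-one
Conditions: H2 (1 atm), 10% Pd/C, EtOAc–MeOH, rt
Reagents that add atoms: none
Why: Hydrogenolysis of a benzyl ether: the O–CH2Ph bond at C3 should cleave under conditions that leave the chromone C2=C3 bond, the C4 carbonyl and all five methyl ethers untouched, whereas Lewis-acid debenzylation would endanger the 5-methoxy group.

**Compound list**

1 | 1,2,3,4-tetramethoxybenzene | COc1ccc(OC)c(OC)c1OC | starting material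
2 | 1-[chloro(methoxy)methyl]-2,3,4,5-tetramethoxybenzene (racemic, not isolated) | COC(Cl)c1cc(OC)c(OC)c(OC)c1OC | intermediate
3 | 2,3,4,5-tetramethoxybenzaldehyde | O=Cc1cc(OC)c(OC)c(OC)c1OC | intermediate
4 | 2-bromo-3,4,5,6-tetramethoxybenzaldehyde | O=Cc1c(Br)c(OC)c(OC)c(OC)c1OC | intermediate
5 | 2-(benzyloxy)-N-methoxy-N-methylacetamide | CON(C)C(=O)COCc1ccccc1 | starting material
6 | 4-methoxyphenylmagnesium bromide | COc1ccc([Mg]Br)cc1 | starting material
7 | bromomagnesium 2-(benzyloxy)-1-[methoxy(methyl)amino]-1-(4-methoxyphenyl)ethan-1-olate (racemic chelate, not isolated) | COc1ccc(C(COCc2ccccc2)(O[Mg]Br)N(C)OC)cc1 | intermediate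
8 | 2-(benzyloxy)-1-(4-methoxyphenyl)ethan-1-one | COc1ccc(C(=O)COCc2ccccc2)cc1 | intermediate
9 | lithium (Z)-2-(benzyloxy)-1-(4-methoxyphenyl)ethen-1-olate (not isolated) | COc1ccc(/C(O[Li])=C/OCc2ccccc2)cc1 | intermediate
10 | 2-(benzyloxy)-3-(2-bromo-3,4,5,6-tetramethoxyphenyl)-3-hydroxy-1-(4-methoxyphenyl)propan-1-one (racemic; syn and anti diastereomers, C2 and C3 not controlled, so no stereodescriptors are given) | COc1ccc(C(=O)C(OCc2ccccc2)C(O)c2c(Br)c(OC)c(OC)c(OC)c2OC)cc1 | intermediate
11 | 2-(benzyloxy)-1-(2-bromo-3,4,5,6-tetramethoxyphenyl)-3-(4-methoxyphenyl)propane-1,3-dione (racemic, labile at C2) | COc1ccc(C(=O)C(OCc2ccccc2)C(=O)c2c(Br)c(OC)c(OC)c(OC)c2OC)cc1 | intermediate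
12 | cesium (E)-2-(benzyloxy)-3-(2-bromo-3,4,5,6-tetramethoxyphenyl)-1-(4-methoxyphenyl)-3-oxoprop-1-en-1-olate (delocalised enolate drawn in the geometry that cyclises; not isolated) | COc1ccc(/C([O-])=C(OCc2ccccc2)/C(=O)c2c(Br)c(OC)c(OC)c(OC)c2OC)cc1.[Cs+] | intermediate
13 | 3-(benzyloxy)-5,6,7,8-tetramethoxy-2-(4-methoxyphenyl)-4H-chromen-4-one | COc1ccc(-c2oc3c(OC)c(OC)c(OC)c(OC)c3c(=O)c2OCc2ccccc2)cc1 | intermediate
14 | 3-hydroxy-5,6,7,8-tetramethoxy-2-(4-methoxyphenyl)-4H-chromen-4-one (achiral) | COc1ccc(-c2oc3c(OC)c(OC)c(OC)c(OC)c3c(=O)c2O)cc1 | target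

**Total steps:** 7. **Longest linear sequence:** 6 (steps 1, 2, 4, 5, 6, 7); step 3 is a one-step side branch.

**Steps most likely to fail**

Step 6. Oxidative addition of copper into the hindered, electron-rich C8a–Br bond may be slow, so base-induced retro-Claisen fragmentation of the diketone or protodehalogenation could outrun ring closure. The fallback changes the leaving group to iodide so that closure can run far below 100 °C. It sets out from aldehyde 3: iodination with I2 and AgOCOCF3 in CH2Cl2 at room temperature should give 2-iodo-3,4,5,6-tetramethoxybenzaldehyde F1. Addition of lithium enolate 9 under the conditions of step 4 should give 2-(benzyloxy)-3-hydroxy-3-(2-iodo-3,4,5,6-tetramethoxyphenyl)-1-(4-methoxyphenyl)propan-1-one F2 as a racemic diastereomer mixture. Dess–Martin oxidation should give 2-(benzyloxy)-1-(2-iodo-3,4,5,6-tetramethoxyphenyl)-3-(4-methoxyphenyl)propane-1,3-dione F3. Treatment with Cs2CO3, CuI and 1,10-phenanthroline in dioxane at 50–60 °C, through cesium (E)-2-(benzyloxy)-3-(2-iodo-3,4,5,6-tetramethoxyphenyl)-1-(4-methoxyphenyl)-3-oxoprop-1-en-1-olate F4, should close ring C and return to the route at 13.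

Step 4. The lithium aldolate of a di-ortho-substituted, electron-rich benzaldehyde may revert to its components, or the addition may stall. The fallback replaces aldol plus oxidation by a C-acylation at the acid oxidation level. It sets out from aldehyde 4: Pinnick oxidation (NaClO2, NaH2PO4, 2-methyl-2-butene, t-BuOH–H2O) should give 2-bromo-3,4,5,6-tetramethoxybenzoic acid F5. Oxalyl chloride with catalytic DMF in CH2Cl2 should give 2-bromo-3,4,5,6-tetramethoxybenzoyl chloride F6. Addition of F6 to lithium enolate 9 (two equivalents, THF, −78 °C, the second equivalent deprotonating the product) should give the diketone directly, returning at 11 and bypassing compound 10 and step 5.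

Step 2. Bromine may attack the formyl-bearing carbon in an ipso sense (loss of the formyl group) or oxidise the aldehyde, since that carbon is activated much like the free position. The fallback reverses the order of functionalisation. It sets out from 1: NBS (1 equiv) in MeCN at 0 °C should give 1-bromo-2,3,4,5-tetramethoxybenzene F7. Rieche formylation at its one remaining C–H (Cl2CHOMe, TiCl4, CH2Cl2, 0 °C), via 1-bromo-2-[chloro(methoxy)methyl]-3,4,5,6-tetramethoxybenzene F8 hydrolysed on work-up, returns to the route at 4.

**Further compounds**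

F1 | step 6 | 2-iodo-3,4,5,6-tetramethoxybenzaldehyde | O=Cc1c(I)c(OC)c(OC)c(OC)c1OC
F2 | step 6 | 2-(benzyloxy)-3-hydroxy-3-(2-iodo-3,4,5,6-tetramethoxyphenyl)-1-(4-methoxyphenyl)propan-1-one (racemic diastereomer mixture) | COc1ccc(C(=O)C(OCc2ccccc2)C(O)c2c(I)c(OC)c(OC)c(OC)c2OC)cc1
F3 | step 6 | 2-(benzyloxy)-1-(2-iodo-3,4,5,6-tetramethoxyphenyl)-3-(4-methoxyphenyl)propane-1,3-dione (racemic, labile at C2) | COc1ccc(C(=O)C(OCc2ccccc2)C(=O)c2c(I)c(OC)c(OC)c(OC)c2OC)cc1
F4 | step 6 | cesium (E)-2-(benzyloxy)-3-(2-iodo-3,4,5,6-tetramethoxyphenyl)-1-(4-methoxyphenyl)-3-oxoprop-1-en-1-olate | COc1ccc(/C([O-])=C(OCc2ccccc2)/C(=O)c2c(I)c(OC)c(OC)c(OC)c2OC)cc1.[Cs+]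
F5 | step 4 | 2-bromo-3,4,5,6-tetramethoxybenzoic acid | OC(=O)c1c(Br)c(OC)c(OC)c(OC)c1OC
F6 | step 4 | 2-bromo-3,4,5,6-tetramethoxybenzoyl chloride | ClC(=O)c1c(Br)c(OC)c(OC)c(OC)c1OC
F7 | step 2 | 1-bromo-2,3,4,5-tetramethoxybenzene | COc1cc(Br)c(OC)c(OC)c1OC
F8 | step 2 | 1-bromo-2-[chloro(methoxy)methyl]-3,4,5,6-tetramethoxybenzene (racemic) | COC(Cl)c1c(Br)c(OC)c(OC)c(OC)c1OC
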